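## Structural features

The target is a five-membered unsaturated lactone (O1, C2 carbonyl, C3, C4, C5) with an enolic hydroxyl on C3, a 4-hydroxyphenyl group (ring B) on C4, and a fully substituted C5 that carries a methyl ester and a benzyl group. The aryl ring of that benzyl group (ring A) is a phenol whose ortho CH2 side chain ends in a 2,2-dimethyloxirane. There are two stereocentres, C5 (R) and the secondary oxirane carbon (R); they lie six bonds apart with an aromatic ring between them, so neither can steer the other and each must be set by a reagent. The fragile points are the trisubstituted epoxide next to a phenol that can open it (5-exo or 6-endo) once deprotonated or once the epoxide is protonated, the acidic and easily oxidised C3 enol, the lactone and ester that share C5, and two electron-rich arenes. The real difficulty is C5: it has no hydrogen, it carries O1, the carboxyl carbon, the benzylic CH2 and the sp2 carbon C4, and it must be formed as one enantiomer; the timing of the epoxide is the second problem. The key step uses the fact that O1, C5 and C4 can be read as the oxygen and the two carbons of an aryl glycidic ester: the C5–O1 bond is made beforehand with defined configuration, and C4, benzylic and para to the ring B oxygen, is the carbon where that epoxide can be ionised and joined to a two-carbon glycolate unit that supplies C3 and C2.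

## Logic of the disconnections

20 to 19: the two aryl O–Si bonds are cut. The phenols stay masked to the end because a phenoxide ortho to the epoxide cyclises, and free phenols would spoil the oxidations and the Lewis acid step. The skeleton is unchanged. The forward step must never release a free phenoxide, so the fluoride has to be buffered.

19 to 17: the C3=C4 enol is taken back to C3–H(OH) and C4–H. A saturated lactone is what a two-bond annulation delivers, and oxidation followed by enolisation erases C3 and C4, so these centres never need control. The forward oxidation must spare the epoxide and stop at the enol.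

17 to 16: the two C–O bonds of the side-chain epoxide are cut. The epoxide cannot pass the Lewis acid step, and in 16 the prenyl group is the only olefin and no enol is present. The second stereocentre becomes one late oxidation. The forward step needs reagent-controlled facial selectivity and a substrate that tolerates mild base.

16 to 13 and 14: C3–C4 and O1–C2 are cut. What remains of the ring is an epoxide (O1, C5, C4) whose C5 configuration is open to asymmetric epoxidation, plus a purchasable two-carbon unit. The ring disappears and the route becomes convergent. The forward step must break only the C4–O bond, leave C5–O untouched, and capture the cation faster than it rearranges.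

13 to 10: the carboxyl carbon is taken back to CH2OH (through 12 and 11). The hydroxymethyl group directs the asymmetric epoxidation and steers it away from the prenyl olefin. The forward oxidations must not open the electron-rich epoxide.

10 to 9: the C4–O and C5–O bonds of the oxirane are cut. The C5 stereocentre becomes a prochiral E-trisubstituted allylic alcohol, and no stereocentre is left. The forward step needs enantiofacial control and a product that survives the catalyst.

9 to 4 and 5: after the alcohol is returned to the ester (8), the future C4=C5 double bond is cut (through 7 and 6) down to a C–C bond made by aldol addition. This splits the molecule into ring A and ring B halves of similar size; 5 cannot enolise, so the pairing is unambiguous. The forward elimination must give the E olefin.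

4 to 1 and 2: the aryl O–Si bond and the ring A C–CH2 bond of the prenyl group are cut. 1 already holds the phenol and the propanoate chain. The forward step must alkylate the phenoxide at carbon and not at oxygen.

## Other disconnections considered

Alternative 1: The cut is made at the quaternary carbon itself: the C5–carboxyl bond and the O1–C2 acyl bond are formed together, and C3–C4 only afterwards.
- Forward: the non-conjugated ketone of diketone A1, acid A2 and the convertible isocyanide A3 would combine in a Passerini reaction to the α-acyloxy amide A4. Base would then condense the glycolate CH2 of A4 onto the aryl ketone to close the butenolide, and the enamide would be solvolysed to the methyl ester.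
- In its favour: one operation assembles all four substituents of C5 at the right oxidation levels. C4 arrives as a ketone, so C3=C4 follows from a condensation without any redox change. No acid-labile epoxide is handled. The sequence from A1 to 20 would be shorter than steps 3 to 12.
- Against it here: C5 is created from a planar ketone, and a Passerini reaction of a ketone offers no dependable catalytic control of configuration, so A4 would be racemic and a resolution would be needed. A1 is a benzyl 1,2-diketone, expected to sit largely as its enol and to offer a second, aryl-conjugated carbonyl group. Turning the N-cyclohexenyl amide into the ester needs acid in methanol, which the aryl silyl ethers and the prenyl group would have to survive.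
- Comparison: in structure both plans fix O1 on C5 before the ring is closed, and the alternative is the better one in convergence and step count. In mechanism its neutral multicomponent step is gentler than the cation of step 9. It makes the stereocentre in the one step that cannot be steered, whereas the chosen plan only has to keep a centre set by a well-understood asymmetric epoxidation. The need for one enantiomer decides against it.

Alternative 2: Three ring bonds are cut at once: C4–C5, C2–C3 and O1–C2.
- Forward: the ketone carbonyl of pyruvate A5, siloxyalkyne A6 and carbon monoxide A7 would be joined on a low-valent metal carbonyl (hetero-Pauson–Khand, a (2+2+1) cyclocarbonylation) to the fully silylated butenolide A8.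
- In its favour: no cut of this ring is more convergent. α-Keto esters are the carbonyl class for which the intermolecular version is best founded, because the ester can chelate the metal. A8 is the enol-protected prenyl butenolide and would need only the epoxidation and the desilylation.
- Against it here: such cyclocarbonylations call for high temperature and pressure of A7. A6 is a thermally fragile, strongly polarised alkyne, and the required orientation (aryl carbon to C5, oxygenated carbon to the new carbonyl) is not secured by any rule for this pair. The prenyl olefin of A5 is a competing two-carbon partner and A5 enolises readily. No enantioselective version applies, so A8 would be racemic.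
- Comparison: in structure this is the more powerful cut, three bonds against two, and it is clearly better in step economy. It also ends at the C3=C4 oxidation level directly, where the chosen plan needs step 11. In mechanism the metallacycle leaves C5 uncontrolled and rests on thin precedent for this substitution pattern, while the chosen plan keeps C5 from step 6 and uses an ionic step with a clear electronic bias. A8 would meet the epoxidation as a silyl enol ether, a selectivity problem that 16 does not have.

Alternative 3: The cut is C3–C4, but in a 4-hydroxy butenolide that does not yet carry ring B (PMB = 4-methoxybenzyl).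
- Forward: base would turn the PMB-oxyacetate of A9 into its enolate, which attacks the thioester carbon and closes the ring (Dieckmann) to A10. Ring B would then be attached at C4 by sulfonylation of the enol oxygen and a Suzuki coupling, followed by PMB removal, epoxidation and desilylation.
- In its favour: Dieckmann closure of α-acyloxy esters is among the most dependable routes to this ring type. It is anionic, runs cold, and has no cation and no rearrangement channel. The thioester is the better acceptor, so the choice between the two carboxyl groups is well founded. C5 is quaternary and cannot epimerise. Late introduction of ring B makes the route modular.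
- Against it here: the difficulty moves into A9, a tartronate with two different carboxyl derivatives on a stereogenic carbon, which would need a desymmetrisation of uncertain selectivity. Any closure onto the methyl ester gives a constitutional isomer. A10 is at least five steps from 20, one of them a PMB cleavage under oxidising or acidic conditions next to a prenyl group and electron-rich rings.
- Comparison: in mechanism the alternative is the better one, since its ring closure is more certain than step 9. In structure the chosen plan brings ring B and C4 into the ring-forming step, where the alternative needs an extra carbon–carbon coupling. In stereocontrol the chosen plan leans on an asymmetric epoxidation of predictable sense, the alternative on a desymmetrisation without close precedent. In step economy the chosen plan is shorter by several steps; the alternative is better for making ring B analogues.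

Key step: step 9

Shorthand in names: TBS = tert-butyldimethylsilyl; ring A benzyl = [4-(TBS-oxy)-3-(3-methylbut-2-en-1-yl)phenyl]methyl; epoxidised ring A benzyl = [4-(TBS-oxy)-3-{[(2R)-3,3-dimethyloxiran-2-yl]methyl}phenyl]methyl; ring B aryl = 4-(TBS-oxy)phenyl; lactone locants O1, C2 (carbonyl), C3, C4, C5 (quaternary) are used for the five-membered ring throughout.

Assumption (chemistry): the sense of induction of L-(+)-tartrate in step 6 and of the D-fructose-derived ketone in step 10 is taken from closely related E-2,3-disubstituted cinnamyl alcohols and prenyl arenes; 5 and 14 are purchased.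

## Route

Step 1
Reactants: 1 methyl 3-(4-hydroxyphenyl)propanoate; 2 1-bromo-3-methylbut-2-ene (prenyl bromide)
Product: 3 methyl 3-[4-hydroxy-3-(3-methylbut-2-en-1-yl)phenyl]propanoate
Conditions: NaH (1.0 equiv), toluene, 0 °C to rt; then 2 (1.0 equiv), rt
Reagents that add atoms: none
Why: Ortho C-alkylation of a sodium phenoxide ion pair in a non-polar solvent, where the tightly paired oxygen is shielded; the para position is blocked, and O-prenyl and doubly prenylated material should be removable by chromatography.

Step 2
Reactants: 3 methyl 3-[4-hydroxy-3-(3-methylbut-2-en-1-yl)phenyl]propanoate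
Product: 4 methyl 3-[4-(TBS-oxy)-3-(3-methylbut-2-en-1-yl)phenyl]propanoate
Conditions: TBSCl, imidazole, DMF, rt
Reagents that add atoms: tert-butyldimethylsilyl chloride, CC(C)(C)[Si](C)(C)Cl
Why: Standard silylation of a phenol; the aryl silyl ether should withstand enolate, hydride, mild Lewis acid and oxidants, and is removed by fluoride at the end.

Step 3
Reactants: 4 methyl 3-[4-(TBS-oxy)-3-(3-methylbut-2-en-1-yl)phenyl]propanoate; 5 4-(TBS-oxy)benzaldehyde
Product: 6 methyl 2-(ring A benzyl)-3-hydroxy-3-(ring B aryl)propanoate (diastereomer mixture)
Conditions: LiN(iPr)2 (1.1 equiv), THF, −78 °C; then 5; AcOH quench at −78 °C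
Reagents that add atoms: none
Why: Aldol addition of a lithium ester enolate to an aldehyde that cannot enolise; both new centres are destroyed in step 4, so the mixture is used as such.

Step 4
Reactants: 6 methyl 2-(ring A benzyl)-3-hydroxy-3-(ring B aryl)propanoate
Product: 8 methyl (E)-2-(ring A benzyl)-3-(ring B aryl)prop-2-enoate, via acetate 7 (not isolated)
Conditions: Ac2O, Et3N, DMAP (cat.), CH2Cl2, 0 °C to rt; then DBU, rt to 40 °C
Reagents that add atoms: none
Why: Acetylation followed by E1cB elimination through the ester enolate; the more stable olefin with the aryl group trans to the ester (E) should dominate, and a minor Z isomer can be removed by chromatography.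

Step 5
Reactants: 8 methyl (E)-2-(ring A benzyl)-3-(ring B aryl)prop-2-enoate
Product: 9 (E)-2-(ring A benzyl)-3-(ring B aryl)prop-2-en-1-ol
Conditions: (i-Bu)2AlH (2.5 equiv), CH2Cl2, −78 to −20 °C; aq. potassium sodium tartrate (KNaC4H4O6)
Reagents that add atoms: none
Why: 1,2-Reduction of a conjugated ester by an aluminium hydride; aryl silyl ethers and the isolated olefin are not affected.

Step 6
Reactants: 9 (E)-2-(ring A benzyl)-3-(ring B aryl)prop-2-en-1-ol
Product: 10 [(2S,3S)-2-(ring A benzyl)-3-(ring B aryl)oxiran-2-yl]methanol
Conditions: Ti(OiPr)4 (10 mol%), L-(+)-diisopropyl tartrate (12 mol%), t-BuOOH (2 equiv, anhydrous), 4 Å molecular sieves, CH2Cl2, −25 °C; cold non-acidic work-up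
Reagents that add atoms: tert-butyl hydroperoxide, CC(C)(C)OO
Why: Sharpless asymmetric epoxidation; the hydroxyl group binds the substrate to the titanium tartrate, so the prenyl olefin is not touched, and L-(+)-tartrate should give the (2S,3S) epoxy alcohol as with other E-2,3-disubstituted cinnamyl alcohols. C2 of 10 becomes C5 of the target; catalytic titanium, low temperature and a non-acidic work-up are chosen to limit opening of the electron-rich benzylic epoxide.

Step 7
Reactants: 10 [(2S,3S)-2-(ring A benzyl)-3-(ring B aryl)oxiran-2-yl]methanol
Product: 11 (2R,3S)-2-(ring A benzyl)-3-(ring B aryl)oxirane-2-carbaldehyde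
Conditions: Dess–Martin periodinane, pyridine, CH2Cl2, 0 °C
Reagents that add atoms: none
Why: Buffered hypervalent iodine oxidation of a primary alcohol; the α-carbon has no hydrogen, so nothing can epimerise, and the formyl group makes the epoxide less prone to ionise than in 10.

Step 8
Reactants: 11 (2R,3S)-2-(ring A benzyl)-3-(ring B aryl)oxirane-2-carbaldehyde
Product: 13 methyl (2R,3S)-2-(ring A benzyl)-3-(ring B aryl)oxirane-2-carboxylate, via glycidic acid 12 (not isolated)
Conditions: NaClO2, NaH2PO4, 2-methylbut-2-ene (large excess), t-BuOH/H2O, 0 °C; then Me3SiCHN2, MeOH/toluene, 0 °C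
Reagents that add atoms: sodium chlorite, [Na+].[O-]Cl=O; trimethylsilyldiazomethane, C[Si](C)(C)C=[N+]=[N-]
Why: Pinnick oxidation with the hypochlorous acid scavenged by excess trisubstituted alkene, which protects the prenyl group and the arenes; the acid is esterified at once so that it is not exposed to acid-catalysed opening.

Step 9
Reactants: 13 methyl (2R,3S)-2-(ring A benzyl)-3-(ring B aryl)oxirane-2-carboxylate; 14 tris(trimethylsilyloxy)ethene
Product: 16 methyl (5R)-5-(ring A benzyl)-4-(ring B aryl)-3-hydroxy-2-oxotetrahydrofuran-5-carboxylate (mixture at C3 and C4), via trimethylsilyl ether 15 (not isolated)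
Conditions: 13 and 14 (3 equiv) premixed, CH2Cl2, −78 °C; BF3·OEt2 (0.3 equiv) added slowly; to −40 °C; then aq. citric acid, THF, rt
Reagents that add atoms: none
Why: BF3 binds the epoxide oxygen and the C4–O bond ionises toward the benzylic cation that the para silyloxy group of ring B stabilises, while the C5–O bond, flanked by the ester, stays intact, so the configuration from step 6 is carried into the lactone. The nucleophilic CH carbon of 14 adds to C4 (C3–C4 bond) and gives a bis(silyloxy)carbenium ion, which the C5 alkoxide captures in a 5-exo-trig closure (O1–C2 bond); loss of hexamethyldisiloxane leaves 15, and the work-up removes the labile secondary trimethylsilyl group. The closest known reaction type is the Lewis acid-promoted opening of aryl epoxides at the benzylic carbon by silyl ketene acetals with lactonisation, a formal (3+2) annulation related to the Mukaiyama reactions. No stereocentre of the target is created: C3 and C4 form as a mixture and are erased in step 11. The step needs C4–O and not C5–O cleavage, which is secured by the benzylic donor on one side and the destabilising ester on the other. It also needs bimolecular capture to outrun the 1,2-shift of the ester or benzyl group from C5 and a Friedel–Crafts closure onto ring A; an excess of the strongly nucleophilic bis-silyl ketene acetal, low temperature and slow addition of a substoichiometric Lewis acid serve this, and the ring A positions ortho to the benzylic CH2 are meta to the silyloxy group and therefore poorly activated. The acid-derived ketene acetal is chosen because even an adduct that fails to close in the flask would be a γ-hydroxy silyl ester that should lactonise in the acidic work-up, and because it frees the C3 hydroxyl without a separate step.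

Step 10
Reactants: 16 methyl (5R)-5-(ring A benzyl)-4-(ring B aryl)-3-hydroxy-2-oxotetrahydrofuran-5-carboxylate
Product: 17 methyl (5R)-5-(epoxidised ring A benzyl)-4-(ring B aryl)-3-hydroxy-2-oxotetrahydrofuran-5-carboxylate (mixture at C3 and C4)
Conditions: D-fructose-derived ketone catalyst (1,2:4,5-di-O-isopropylidene-β-D-erythro-2,3-hexodiulo-2,6-pyranose, 30 mol%), KHSO5 (as Oxone, 2KHSO5·KHSO4·K2SO4), K2CO3, Bu4NHSO4 (cat.), Na2B4O7/Na2EDTA buffer, MeCN/CH2(OMe)2/H2O, 0 °C
Reagents that add atoms: potassium peroxymonosulfate, [K+].[O-]S(=O)(=O)OO
Why: Shi epoxidation by a chiral dioxirane through a spiro transition state; with ArCH2CH=CMe2 olefins the D-fructose-derived ketone should give the (R) configuration at the CH carbon. The prenyl group is the only olefin in 16 and no enol is present, so there is no competing site; the existing centres are remote and the selectivity is under reagent control.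

Step 11
Reactants: 17 methyl (5R)-5-(epoxidised ring A benzyl)-4-(ring B aryl)-3-hydroxy-2-oxotetrahydrofuran-5-carboxylate
Product: 19 methyl (5R)-5-(epoxidised ring A benzyl)-4-(ring B aryl)-3-hydroxy-2-oxo-2,5-dihydrofuran-5-carboxylate, via 2,3-dioxo lactone 18 (not isolated)
Conditions: Dess–Martin periodinane (1.2 equiv), pyridine, CH2Cl2, 0 °C
Reagents that add atoms: none
Why: Oxidation of the α-hydroxy lactone gives the 2,3-dioxo lactone, whose C4–H is benzylic and α to the ketone, so it should tautomerise at once to the conjugated enol and thereby merge all C3/C4 isomers into one compound. The buffered periodinane leaves the epoxide alone, and only a small excess is used so that the enol is not oxidised further.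

Step 12
Reactants: 19 methyl (5R)-5-(epoxidised ring A benzyl)-4-(ring B aryl)-3-hydroxy-2-oxo-2,5-dihydrofuran-5-carboxylate
Product: 20 methyl (2R)-2-[(3-{[(2R)-3,3-dimethyloxiran-2-yl]methyl}-4-hydroxyphenyl)methyl]-4-hydroxy-3-(4-hydroxyphenyl)-5-oxo-2,5-dihydrofuran-2-carboxylate (CNP0331593.1)
Conditions: Bu4NF (2.5 equiv), AcOH (4 equiv), THF, 0 °C; pH 5 phosphate work-up
Reagents that add atoms: none
Why: Fluoride cleavage of the two aryl silyl ethers; acetic acid keeps each liberated phenol protonated, so the ring A oxygen cannot open the neighbouring epoxide as a phenoxide, and neither stereocentre is touched.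

## Compound list

1 | methyl 3-(4-hydroxyphenyl)propanoate | COC(=O)CCc1ccc(O)cc1 | starting material
2 | 1-bromo-3-methylbut-2-ene (prenyl bromide) | CC(C)=CCBr | starting material
3 | methyl 3-[4-hydroxy-3-(3-methylbut-2-en-1-yl)phenyl]propanoate | COC(=O)CCc1ccc(O)c(CC=C(C)C)c1 | intermediate
4 | methyl 3-[4-(tert-butyldimethylsilyloxy)-3-(3-methylbut-2-en-1-yl)phenyl]propanoate | COC(=O)CCc1ccc(O[Si](C)(C)C(C)(C)C)c(CC=C(C)C)c1 | intermediate
5 | 4-(tert-butyldimethylsilyloxy)benzaldehyde | O=Cc1ccc(O[Si](C)(C)C(C)(C)C)cc1 | starting material
6 | methyl 2-{[4-(tert-butyldimethylsilyloxy)-3-(3-methylbut-2-en-1-yl)phenyl]methyl}-3-[4-(tert-butyldimethylsilyloxy)phenyl]-3-hydroxypropanoate (racemic, diastereomer mixture) | COC(=O)C(Cc1ccc(O[Si](C)(C)C(C)(C)C)c(CC=C(C)C)c1)C(O)c1ccc(O[Si](C)(C)C(C)(C)C)cc1 | intermediate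
7 | methyl 3-acetoxy-2-{[4-(tert-butyldimethylsilyloxy)-3-(3-methylbut-2-en-1-yl)phenyl]methyl}-3-[4-(tert-butyldimethylsilyloxy)phenyl]propanoate (not isolated) | COC(=O)C(Cc1ccc(O[Si](C)(C)C(C)(C)C)c(CC=C(C)C)c1)C(OC(C)=O)c1ccc(O[Si](C)(C)C(C)(C)C)cc1 | intermediate
8 | methyl (E)-2-{[4-(tert-butyldimethylsilyloxy)-3-(3-methylbut-2-en-1-yl)phenyl]methyl}-3-[4-(tert-butyldimethylsilyloxy)phenyl]prop-2-enoate | COC(=O)/C(Cc1ccc(O[Si](C)(C)C(C)(C)C)c(CC=C(C)C)c1)=C/c1ccc(O[Si](C)(C)C(C)(C)C)cc1 | intermediate
9 | (E)-2-{[4-(tert-butyldimethylsilyloxy)-3-(3-methylbut-2-en-1-yl)phenyl]methyl}-3-[4-(tert-butyldimethylsilyloxy)phenyl]prop-2-en-1-ol | OC/C(Cc1ccc(O[Si](C)(C)C(C)(C)C)c(CC=C(C)C)c1)=C/c1ccc(O[Si](C)(C)C(C)(C)C)cc1 | intermediate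
10 | [(2S,3S)-2-{[4-(tert-butyldimethylsilyloxy)-3-(3-methylbut-2-en-1-yl)phenyl]methyl}-3-[4-(tert-butyldimethylsilyloxy)phenyl]oxiran-2-yl]methanol | OC[C@]1(Cc2ccc(O[Si](C)(C)C(C)(C)C)c(CC=C(C)C)c2)O[C@H]1c1ccc(O[Si](C)(C)C(C)(C)C)cc1 | intermediate
11 | (2R,3S)-2-{[4-(tert-butyldimethylsilyloxy)-3-(3-methylbut-2-en-1-yl)phenyl]methyl}-3-[4-(tert-butyldimethylsilyloxy)phenyl]oxirane-2-carbaldehyde | O=C[C@]1(Cc2ccc(O[Si](C)(C)C(C)(C)C)c(CC=C(C)C)c2)O[C@H]1c1ccc(O[Si](C)(C)C(C)(C)C)cc1 | intermediate
12 | (2R,3S)-2-{[4-(tert-butyldimethylsilyloxy)-3-(3-methylbut-2-en-1-yl)phenyl]methyl}-3-[4-(tert-butyldimethylsilyloxy)phenyl]oxirane-2-carboxylic acid (not isolated) | OC(=O)[C@]1(Cc2ccc(O[Si](C)(C)C(C)(C)C)c(CC=C(C)C)c2)O[C@H]1c1ccc(O[Si](C)(C)C(C)(C)C)cc1 | intermediate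
13 | methyl (2R,3S)-2-{[4-(tert-butyldimethylsilyloxy)-3-(3-methylbut-2-en-1-yl)phenyl]methyl}-3-[4-(tert-butyldimethylsilyloxy)phenyl]oxirane-2-carboxylate (benzyl and aryl cis) | COC(=O)[C@]1(Cc2ccc(O[Si](C)(C)C(C)(C)C)c(CC=C(C)C)c2)O[C@H]1c1ccc(O[Si](C)(C)C(C)(C)C)cc1 | intermediate
14 | tris(trimethylsilyloxy)ethene | C[Si](C)(C)OC=C(O[Si](C)(C)C)O[Si](C)(C)C | starting material
15 | methyl (5R)-5-{[4-(tert-butyldimethylsilyloxy)-3-(3-methylbut-2-en-1-yl)phenyl]methyl}-4-[4-(tert-butyldimethylsilyloxy)phenyl]-2-oxo-3-(trimethylsilyloxy)tetrahydrofuran-5-carboxylate (lactone locants; mixture at C3 and C4; not isolated) | COC(=O)[C@]1(Cc2ccc(O[Si](C)(C)C(C)(C)C)c(CC=C(C)C)c2)OC(=O)C(O[Si](C)(C)C)C1c1ccc(O[Si](C)(C)C(C)(C)C)cc1 | intermediate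
16 | methyl (5R)-5-{[4-(tert-butyldimethylsilyloxy)-3-(3-methylbut-2-en-1-yl)phenyl]methyl}-4-[4-(tert-butyldimethylsilyloxy)phenyl]-3-hydroxy-2-oxotetrahydrofuran-5-carboxylate (lactone locants; mixture at C3 and C4) | COC(=O)[C@]1(Cc2ccc(O[Si](C)(C)C(C)(C)C)c(CC=C(C)C)c2)OC(=O)C(O)C1c1ccc(O[Si](C)(C)C(C)(C)C)cc1 | intermediate
17 | methyl (5R)-5-{[4-(tert-butyldimethylsilyloxy)-3-{[(2R)-3,3-dimethyloxiran-2-yl]methyl}phenyl]methyl}-4-[4-(tert-butyldimethylsilyloxy)phenyl]-3-hydroxy-2-oxotetrahydrofuran-5-carboxylate (lactone locants; mixture at C3 and C4) | COC(=O)[C@]1(Cc2ccc(O[Si](C)(C)C(C)(C)C)c(C[C@H]3OC3(C)C)c2)OC(=O)C(O)C1c1ccc(O[Si](C)(C)C(C)(C)C)cc1 | intermediate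
18 | methyl (5R)-5-{[4-(tert-butyldimethylsilyloxy)-3-{[(2R)-3,3-dimethyloxiran-2-yl]methyl}phenyl]methyl}-4-[4-(tert-butyldimethylsilyloxy)phenyl]-2,3-dioxotetrahydrofuran-5-carboxylate (lactone locants; mixture at C4; not isolated) | COC(=O)[C@]1(Cc2ccc(O[Si](C)(C)C(C)(C)C)c(C[C@H]3OC3(C)C)c2)OC(=O)C(=O)C1c1ccc(O[Si](C)(C)C(C)(C)C)cc1 | intermediate
19 | methyl (5R)-5-{[4-(tert-butyldimethylsilyloxy)-3-{[(2R)-3,3-dimethyloxiran-2-yl]methyl}phenyl]methyl}-4-[4-(tert-butyldimethylsilyloxy)phenyl]-3-hydroxy-2-oxo-2,5-dihydrofuran-5-carboxylate (lactone locants) | COC(=O)[C@]1(Cc2ccc(O[Si](C)(C)C(C)(C)C)c(C[C@H]3OC3(C)C)c2)OC(=O)C(O)=C1c1ccc(O[Si](C)(C)C(C)(C)C)cc1 | intermediate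
20 | methyl (2R)-2-[(3-{[(2R)-3,3-dimethyloxiran-2-yl]methyl}-4-hydroxyphenyl)methyl]-4-hydroxy-3-(4-hydroxyphenyl)-5-oxo-2,5-dihydrofuran-2-carboxylate (CNP0331593.1) | COC(=O)[C@]1(Cc2ccc(O)c(C[C@H]3OC3(C)C)c2)OC(=O)C(O)=C1c1ccc(O)cc1 | target

## Step count and least certain steps

Total: 12 steps. Longest linear sequence: 12 steps (1 to 20); 2, 5 and 14 are purchased and enter in steps 1, 3 and 9.

Step 9 (key step). The most likely failure is that, after ionisation, migration of the ester or the benzyl group from C5 to C4 (an oxyanion-driven 1,2-shift) or arylation by ring A wins over bimolecular capture. The cation is long-lived because of the para oxygen donor and the nucleophile is bulky; desilylation of the ketene acetal by the Lewis acid would starve the capture further. The fallback sets out from 13 and comes back at 20: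
- Oxidative opening of the epoxide with DMSO and catalytic acid (Kornblum-type oxidation of an epoxide to an α-hydroxy ketone, the solvent acting as the trap) would give methyl (2R)-2-hydroxy-2-(ring A benzyl)-3-oxo-3-(ring B aryl)propanoate F1, with the C5–O bond again untouched.
- Acylation of the tertiary hydroxyl with (triisopropylsilyloxy)acetyl chloride, pyridine and DMAP would give the α-acyloxy ketone F2.
- LiN(SiMe3)2 in THF at −78 °C would add the ester enolate to the aryl ketone and close the lactone as the C4 carbinol F3.
- Acid-catalysed dehydration through the para-silyloxybenzyl cation would give the fully silylated butenolide F4 (identical in structure with A8).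
- Epoxidation of F4 under the conditions of step 10 would give the epoxide F5, and buffered fluoride as in step 12 would remove all three silyl groups to give 20.

This fallback forms C3–C4 by enolate addition to a ketone instead of capture of a cation. It costs three more steps and exposes a silyl enol ether to the dioxirane.

Step 6. The most likely failure is opening of the product epoxide at the benzylic carbon by isopropanol, tartrate or hydroperoxide under the Lewis acidity of the titanium alkoxide, during the reaction or the work-up, because ring B is a para donor; slow turnover caused by the 2-benzyl group would lengthen the exposure. The fallback sets out from 9 and comes back at 10: a vanadium-catalysed asymmetric epoxidation with VO(OiPr)3 (1 to 2 mol%) and a chiral C2-symmetric bishydroxamic acid ligand, the enantiomer of the ligand being chosen to give the (2S,3S) product, with aqueous t-BuOOH in toluene at 0 °C. It uses a different metal, ligand class and mode of activation, has no strongly Lewis acidic alkoxide, and tolerates water. The crude 10 would be oxidised at once as in step 7. No new compound is involved (entry F0).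

Step 8. The most likely failure is acid-catalysed opening or fragmentation of the glycidic acid in the chlorite medium (pH 3 to 4) and before esterification, and chlorination of the prenyl olefin if the scavenger is used up. The fallback sets out from 10 and comes back at 13: oxidation of the alcohol straight to the carboxylate with TEMPO (cat.), NaClO2 and NaOCl (cat.) in MeCN/phosphate buffer at pH 6.8 would give the sodium glycidate F6, which would be kept as its salt without acidification and alkylated with MeI in DMF. The free acid and the acidic medium are avoided, and the ester is made by carboxylate alkylation instead of from a diazo compound.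

Step 10. The most likely failure is poor facial selectivity, since there is no substrate bias and the ortho silyloxy group crowds the olefin, or base-induced loss at pH about 10.5 (lactone hydrolysis, or cleavage of an aryl silyl ether followed by attack of the phenoxide on the new epoxide). The fallback sets out from 16 and comes back at 19: buffered mCPBA (NaHCO3, CH2Cl2, 0 °C) would epoxidise the only olefin without base and without facial bias, giving 17 together with its epoxide epimer F7. Oxidation as in step 11 would merge the C3/C4 isomers and give 19 and its epoxide epimer F8, which differ at one of two stereocentres and would be separated by chromatography before step 12. This replaces catalyst control by an achiral peracid and a separation of diastereomers, at the cost of about half the material.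

## Further compounds

F1 | step 9 | methyl (2R)-2-{[4-(tert-butyldimethylsilyloxy)-3-(3-methylbut-2-en-1-yl)phenyl]methyl}-3-[4-(tert-butyldimethylsilyloxy)phenyl]-2-hydroxy-3-oxopropanoate | COC(=O)[C@](Cc1ccc(O[Si](C)(C)C(C)(C)C)c(CC=C(C)C)c1)(O)C(=O)c1ccc(O[Si](C)(C)C(C)(C)C)cc1
F2 | step 9 | methyl (2R)-2-{[4-(tert-butyldimethylsilyloxy)-3-(3-methylbut-2-en-1-yl)phenyl]methyl}-3-[4-(tert-butyldimethylsilyloxy)phenyl]-3-oxo-2-{[(triisopropylsilyloxy)acetyl]oxy}propanoate | COC(=O)[C@](Cc1ccc(O[Si](C)(C)C(C)(C)C)c(CC=C(C)C)c1)(OC(=O)CO[Si](C(C)C)(C(C)C)C(C)C)C(=O)c1ccc(O[Si](C)(C)C(C)(C)C)cc1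
F3 | step 9 | methyl (5R)-5-{[4-(tert-butyldimethylsilyloxy)-3-(3-methylbut-2-en-1-yl)phenyl]methyl}-4-[4-(tert-butyldimethylsilyloxy)phenyl]-4-hydroxy-2-oxo-3-(triisopropylsilyloxy)tetrahydrofuran-5-carboxylate (lactone locants; mixture at C3 and C4) | COC(=O)[C@]1(Cc2ccc(O[Si](C)(C)C(C)(C)C)c(CC=C(C)C)c2)OC(=O)C(O[Si](C(C)C)(C(C)C)C(C)C)C1(O)c1ccc(O[Si](C)(C)C(C)(C)C)cc1
F4 | step 9 | methyl (5R)-5-{[4-(tert-butyldimethylsilyloxy)-3-(3-methylbut-2-en-1-yl)phenyl]methyl}-4-[4-(tert-butyldimethylsilyloxy)phenyl]-2-oxo-3-(triisopropylsilyloxy)-2,5-dihydrofuran-5-carboxylate (lactone locants) | COC(=O)[C@]1(Cc2ccc(O[Si](C)(C)C(C)(C)C)c(CC=C(C)C)c2)OC(=O)C(O[Si](C(C)C)(C(C)C)C(C)C)=C1c1ccc(O[Si](C)(C)C(C)(C)C)cc1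
F5 | step 9 | methyl (5R)-5-{[4-(tert-butyldimethylsilyloxy)-3-{[(2R)-3,3-dimethyloxiran-2-yl]methyl}phenyl]methyl}-4-[4-(tert-butyldimethylsilyloxy)phenyl]-2-oxo-3-(triisopropylsilyloxy)-2,5-dihydrofuran-5-carboxylate (lactone locants) | COC(=O)[C@]1(Cc2ccc(O[Si](C)(C)C(C)(C)C)c(C[C@H]3OC3(C)C)c2)OC(=O)C(O[Si](C(C)C)(C(C)C)C(C)C)=C1c1ccc(O[Si](C)(C)C(C)(C)C)cc1
F0 | step 6 | none | none
F6 | step 8 | sodium (2R,3S)-2-{[4-(tert-butyldimethylsilyloxy)-3-(3-methylbut-2-en-1-yl)phenyl]methyl}-3-[4-(tert-butyldimethylsilyloxy)phenyl]oxirane-2-carboxylate | [Na+].[O-]C(=O)[C@]1(Cc2ccc(O[Si](C)(C)C(C)(C)C)c(CC=C(C)C)c2)O[C@H]1c1ccc(O[Si](C)(C)C(C)(C)C)cc1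
F7 | step 10 | methyl (5R)-5-{[4-(tert-butyldimethylsilyloxy)-3-{[(2S)-3,3-dimethyloxiran-2-yl]methyl}phenyl]methyl}-4-[4-(tert-butyldimethylsilyloxy)phenyl]-3-hydroxy-2-oxotetrahydrofuran-5-carboxylate (lactone locants; mixture at C3 and C4) | COC(=O)[C@]1(Cc2ccc(O[Si](C)(C)C(C)(C)C)c(C[C@@H]3OC3(C)C)c2)OC(=O)C(O)C1c1ccc(O[Si](C)(C)C(C)(C)C)cc1
F8 | step 10 | methyl (5R)-5-{[4-(tert-butyldimethylsilyloxy)-3-{[(2S)-3,3-dimethyloxiran-2-yl]methyl}phenyl]methyl}-4-[4-(tert-butyldimethylsilyloxy)phenyl]-3-hydroxy-2-oxo-2,5-dihydrofuran-5-carboxylate (lactone locants) | COC(=O)[C@]1(Cc2ccc(O[Si](C)(C)C(C)(C)C)c(C[C@@H]3OC3(C)C)c2)OC(=O)C(O)=C1c1ccc(O[Si](C)(C)C(C)(C)C)cc1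
A1 | alternative 1 | 3-[4-(tert-butyldimethylsilyloxy)-3-(3-methylbut-2-en-1-yl)phenyl]-1-[4-(tert-butyldimethylsilyloxy)phenyl]propane-1,2-dione | O=C(Cc1ccc(O[Si](C)(C)C(C)(C)C)c(CC=C(C)C)c1)C(=O)c1ccc(O[Si](C)(C)C(C)(C)C)cc1
A2 | alternative 1 | (tert-butyldimethylsilyloxy)acetic acid | OC(=O)CO[Si](C)(C)C(C)(C)C
A3 | alternative 1 | 1-isocyanocyclohex-1-ene | [C-]#[N+]C1=CCCCC1
A4 | alternative 1 | Passerini adduct, the α-acyloxy α-(N-cyclohexenylcarboxamido) ketone with C5 configured as in the target | O=C(NC1=CCCCC1)[C@](Cc2ccc(O[Si](C)(C)C(C)(C)C)c(CC=C(C)C)c2)(OC(=O)CO[Si](C)(C)C(C)(C)C)C(=O)c1ccc(O[Si](C)(C)C(C)(C)C)cc1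
A5 | alternative 2 | methyl 3-[4-(tert-butyldimethylsilyloxy)-3-(3-methylbut-2-en-1-yl)phenyl]-2-oxopropanoate | COC(=O)C(=O)Cc1ccc(O[Si](C)(C)C(C)(C)C)c(CC=C(C)C)c1
A6 | alternative 2 | tert-butyldimethyl(4-{[(triisopropylsilyl)oxy]ethynyl}phenoxy)silane | CC(C)[Si](OC#Cc1ccc(O[Si](C)(C)C(C)(C)C)cc1)(C(C)C)C(C)C
A7 | alternative 2 | carbon monoxide | [C-]#[O+]
A8 | alternative 2 | fully silylated prenyl butenolide with C5 configured as in the target | COC(=O)[C@]1(Cc2ccc(O[Si](C)(C)C(C)(C)C)c(CC=C(C)C)c2)OC(=O)C(O[Si](C(C)C)(C(C)C)C(C)C)=C1c1ccc(O[Si](C)(C)C(C)(C)C)cc1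
A9 | alternative 3 | 1-methyl 3-S-ethyl 2-{[4-(tert-butyldimethylsilyloxy)-3-(3-methylbut-2-en-1-yl)phenyl]methyl}-2-({[(4-methoxyphenyl)methoxy]acetyl}oxy)-3-thiomalonate, configured to give C5 as in the target | COC(=O)[C@](Cc1ccc(O[Si](C)(C)C(C)(C)C)c(CC=C(C)C)c1)(OC(=O)COCc1ccc(OC)cc1)C(=O)SCC
A10 | alternative 3 | methyl 5-(ring A benzyl)-4-hydroxy-3-[(4-methoxyphenyl)methoxy]-2-oxo-2,5-dihydrofuran-5-carboxylate with C5 configured as in the target (lactone locants) | COC(=O)[C@]1(Cc2ccc(O[Si](C)(C)C(C)(C)C)c(CC=C(C)C)c2)OC(=O)C(OCc2ccc(OC)cc2)=C1O
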